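Compounds are numbered 1–23 in the order in which they appear in the steps, and the same numbers are used in the reasoning before the steps.

## Analysis of the target

The target 23 is a diaryl ether of two benzene rings; it has no stereocentre and no configurationally stable axis. Ring A is pentasubstituted: C1 carries the methyl ester, C2 the ether oxygen, C3 a methoxy group, C4 chlorine and C5 a free hydroxyl, so that only C6 bears hydrogen. Ring B carries the ether oxygen at C1, a free carboxylic acid at C2, a hydroxyl at C3 and a methyl group at C5. Ring B is a 2,6-dioxygenated benzoic acid and can lose CO2 in strong acid or on heating; the aryl chloride rules out hydrogenolysis; both phenols are oxidisable. The two carboxyl groups must stay distinguishable throughout, methyl ester on ring A and free acid on ring B. Two things make the synthesis hard. The ether joins a ring A oxygen flanked by OMe and CO2Me to a ring B carbon next to a carboxyl, which is a poor case for aryl–oxygen coupling. The chlorine sits at C4 between OMe and OH, where electrophilic chlorination would have to compete with C6. The strategy rests on ring B: its contiguous C1(O)–C2(CO2H)–C3(OH) triad and its C5 methyl map onto a 3-carboxy-4-oxy-6-methyl-2-pyrone (pyrone C3, C4, C5, C6 become ring B C2, C3, C4, C5). Ring B C1 and C6 then come from a two-carbon aryloxyacetylene already attached to the ring A oxygen.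

## Retrosynthetic reasoning

**Protecting groups (23 from 22 from 21).** The last bond cut is the O–allyl bond of the ring B ester in 22. Palladium-catalysed allyl transfer frees the acid at room temperature under neutral conditions, so the decarboxylation-prone acid never meets acid or heat. One step earlier the two acetal C–O bonds of 21 are cut by acid while the ring B carboxyl is still an ester and cannot decarboxylate. An allyl ester on ring B against a methyl ester on ring A keeps the two carboxyls distinct from the start.

**Ring B (21 from 13 and 19).** Ring B bonds C1–C2 and C5–C6 are cut, which returns ring B to pyrone 19 and the ring A alkynyl ether 13. The cut is made here because it removes the hindered aryl–oxygen coupling altogether: the ether oxygen is attached to ring A as a simple phenol derivative and ring B is grown on it. All four ring B substituents arrive at their final oxidation level, so only deprotections follow. The forward reaction has to be a regioselective inverse-demand [4+2] cycloaddition that passes through bicyclic lactone 20 and aromatises by decarboxylative cycloreversion.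

**Alkynyl ether (13 from 11 from 9 from 8).** The triple bond is traced back to an O-vinyl group. The O–C(sp2) bond of 9 is cut to phenol 8 (copper-mediated vinylation). The alkyne then comes from bromination to 10, loss of HBr to 11 and a second dehydrobromination through acetylide 12. The more usual entry to alkynyl ethers through halogen–lithium exchange was set aside, because an alkyllithium would not spare the ring A methyl ester. A hindered lithium amide at low temperature should.

**Ring A (8 from 7 from 6 from 4 from 3 from 1).** The acetal of 8 is put selectively on the C5 hydroxyl of 7, which is the only one not hydrogen-bonded to the ester. The C5–O bond of 6 is cut to 4 (para-hydroxylation through sulfate 5), and the C1–carbon bond of 3 is cut to phenol 1 (ortho-formylation through 2, then oxidation to 4). The chlorine is bought in with 1 on purpose. In 1 the single free hydroxyl sends the carbon substituent to its only free ortho position and the new oxygen to its para position, so all five ring A substituents are placed without a regiochemical choice. A late chlorination of a chlorine-free ring A would have had to distinguish C4 from C6.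

**Pyrone (19 from 18 from 14 and 15).** The acetal of 19 goes back to hydroxypyrone 18. In 18 the lactone O–C(=O) bond and the C3–C4 bond are cut, which gives malonate 14 and the acetylketene 16 that dioxinone 15 releases on heating; the open-chain tricarbonyl 17 lies between. The diallyl ester is chosen so that the ester left on the pyrone is already the allyl ester needed at the end.

## Alternatives that were turned down

**Alternative 1:** Ring A is grown on ring B. Ring A bonds C1–C2 and C4–C5 are cut. In the forward key step the enolate of aryloxyacetone A2 adds through its aryloxy-bearing carbon to dimethyl fumarate A3, and the methyl ketone carbon then closes onto the far ester to give the racemic trans cyclohexane-1,3-dione A1.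
- For it: the ether oxygen is installed by simple O-alkylation of a ring B phenol, the materials are cheap and no alkynyl ether is needed. Chlorination would go to C4 without question, because C4 lies between the two carbonyls. On this point it is as secure as the chosen route and does not depend on a speciality phenol.
- Against it: in A1 the aryloxy group is beta to the ester carbonyl, so the basic conditions of the ring closure invite E1cB loss of the ring B phenoxide. After chlorination the ring must still be dehydrogenated. The two resulting hydroxyls must then be told apart, with the more hindered C3 oxygen methylated and the C5 oxygen left free, which runs against the inherent reactivity.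
- Comparison: the chosen route is no shorter before its key step, but after it only two deprotections remain, with every substituent already at its final oxidation level and position.

**Alternative 2:** Ring B is built by Danheiser benzannulation. Heating 3-methylcyclobut-2-en-1-one A5 with the internal ring A alkynyl ether A6 gives a vinylketene, which adds to the alkyne; the new cyclobutenone opens and recloses to phenol A4.
- For it: the ketene is strongly electrophilic and carries no deactivating donor, so this ring formation is probably faster and kinetically more dependable than a cycloaddition onto an alkoxy-substituted pyrone. The C3 hydroxyl is also delivered unprotected.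
- Against it: the ring B C2 carbon must arrive as a silyloxymethyl group, since an ester on the alkyne would make it a push–pull alkyne that reacts poorly with ketenes. Desilylation and two oxidations then have to be run next to a free phenol and electron-rich rings. A6 is an internal alkynyl ether that is harder to make in the presence of the methyl ester than the terminal 13, and A5 is volatile and sensitive.
- Comparison: the chosen route gives up some reactivity in the ring-forming step, and in return brings the carboxyl in at the right oxidation level as an orthogonal ester from a stable, crystalline-type pyrone.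

**Alternative 3:** An aryne three-component coupling. The O–C1 bond of ring B and the C2–carboxyl bond are cut. Fluoride converts silyl triflate A8 into the aryne, the phenoxide of A9 adds at the aryne carbon remote from the acetal oxygen, and the aryl anion is carboxylated in the same flask to give acid A7.
- For it: it is the most convergent of the four. It forms the hindered ether without a metal and places the carboxyl in one operation, with regiochemistry set by the inductive effect of the alkoxy group. On brevity of bond construction it is stronger than the chosen route.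
- Against it: the phenoxide of A9 is flanked on both sides and is a weak nucleophile. The aryl anion is more easily protonated than carboxylated, and any proton source, including unreacted A9, gives the ether without the carboxyl. Ring A cannot carry its methyl ester, because the aryl anion would close onto it, so it travels as an acetal. After the key step the acetal must be hydrolysed and oxidised, and the new ring A acid must be esterified selectively beside the ring B acid.
- Comparison: the chosen route has a longer preparation of its ring A partner, but it keeps the two carboxyls distinct from the first step and has no competition between protonation and carboxylation.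

Key step: step 11

Remark on the chemistry: 3-chloro-2-methoxyphenol (1) is taken to be a purchasable catalogue phenol.

## Route

Step 1
Reactants: 1 3-chloro-2-methoxyphenol
Product: 3 4-chloro-2-hydroxy-3-methoxybenzaldehyde, via benzylic alcohol 2 (not isolated)
Conditions: MgCl2, Et3N, (CH2O)n, MeCN, reflux; aq. HCl
Reagents that add atoms: paraformaldehyde (formaldehyde), C=O
Why: Magnesium-mediated ortho-formylation (Casnati–Skattebøl type): the magnesium phenoxide delivers formaldehyde to C6, the only free ortho position, and the benzylic alkoxide 2 is oxidised to the aldehyde by hydride transfer to a second formaldehyde; the aryl chloride and the methyl ether are inert.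

Step 2
Reactants: 3 4-chloro-2-hydroxy-3-methoxybenzaldehyde
Product: 4 4-chloro-2-hydroxy-3-methoxybenzoic acid
Conditions: NaClO2, NaH2PO4, 2-methyl-2-butene, t-BuOH/H2O, rt
Reagents that add atoms: NaClO2 (sodium chlorite), [Na+].[O-]Cl=O
Why: Pinnick oxidation: chlorous acid adds to the aldehyde and fragments to the acid and HOCl, which the alkene scavenges so that the free para position of the phenol is not chlorinated.

Step 3
Reactants: 4 4-chloro-2-hydroxy-3-methoxybenzoic acid
Product: 6 4-chloro-2,5-dihydroxy-3-methoxybenzoic acid, via aryl sulfate 5 (not isolated)
Conditions: K2S2O8, aq. NaOH, 0 °C to rt; then HCl, H2O, 90 °C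
Reagents that add atoms: K2S2O8 (potassium peroxodisulfate), [K+].[K+].[O-]S(=O)(=O)OOS(=O)(=O)[O-]
Why: Elbs persulfate oxidation: the phenoxide attacks the peroxide oxygen through C5, the only free position ortho or para to the phenoxide oxygen, and the aryl sulfate 5 is hydrolysed in hot acid; sulfation deactivates the ring and limits over-oxidation.

Step 4
Reactants: 6 4-chloro-2,5-dihydroxy-3-methoxybenzoic acid
Product: 7 methyl 4-chloro-2,5-dihydroxy-3-methoxybenzoate
Conditions: MeOH, H2SO4 (cat.), reflux, argon
Reagents that add atoms: methanol, CO
Why: Fischer esterification in excess methanol; the phenols do not esterify and exclusion of air protects the hydroquinone.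

Step 5
Reactants: 7 methyl 4-chloro-2,5-dihydroxy-3-methoxybenzoate
Product: 8 methyl 4-chloro-2-hydroxy-3-methoxy-5-(methoxymethoxy)benzoate
Conditions: MOMCl (1.05 equiv), iPr2NEt, CH2Cl2, 0 °C
Reagents that add atoms: chloromethyl methyl ether (MOMCl), COCCl
Why: Chemoselective O-alkylation: the C5 hydroxyl is acidified by the ortho chlorine and is free of hydrogen bonding, whereas the C2 hydroxyl is hydrogen-bonded to the ester carbonyl and flanked on both sides.

Step 6
Reactants: 8 methyl 4-chloro-2-hydroxy-3-methoxy-5-(methoxymethoxy)benzoate
Product: 9 methyl 4-chloro-2-(ethenyloxy)-3-methoxy-5-(methoxymethoxy)benzoate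
Conditions: Cu(OAc)2 (1 equiv), 2,4,6-trivinylcyclotriboroxane–pyridine complex, pyridine, CH2Cl2, rt, air
Reagents that add atoms: 2,4,6-trivinylcyclotriboroxane–pyridine complex, C=CB1OB(C=C)OB(C=C)O1.c1ccncc1
Why: Chan–Lam-type oxidative O-vinylation: a vinyl group passes from boron to divalent copper, the phenoxide binds, and C–O reductive elimination from trivalent copper gives the aryl vinyl ether at room temperature, which spares the ester, the acetal and the aryl chloride.

Step 7
Reactants: 9 methyl 4-chloro-2-(ethenyloxy)-3-methoxy-5-(methoxymethoxy)benzoate
Product: 11 methyl 2-[(2-bromoethenyl)oxy]-4-chloro-3-methoxy-5-(methoxymethoxy)benzoate (E/Z mixture), via dibromide 10 (not isolated)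
Conditions: Br2 (1.0 equiv), CH2Cl2, −78 °C; then DBU, −78 °C to rt
Reagents that add atoms: bromine, BrBr
Why: Addition of bromine to the enol ether double bond is far faster than ring bromination at −78 °C; DBU then removes HBr from dibromide 10 by loss of the ionisable bromide next to oxygen, and both geometric isomers of 11 serve in step 8.

Step 8
Reactants: 11 methyl 2-[(2-bromoethenyl)oxy]-4-chloro-3-methoxy-5-(methoxymethoxy)benzoate (E/Z mixture)
Product: 13 methyl 4-chloro-2-(ethynyloxy)-3-methoxy-5-(methoxymethoxy)benzoate, via lithium acetylide 12 (not isolated)
Conditions: LiN(iPr)2 (2.5 equiv), THF, −78 °C; then H2O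
Reagents that add atoms: none
Why: Base-induced dehydrobromination of a 2-bromovinyl ether to an alkynyl ether: the Z isomer undergoes anti E2 elimination, the E isomer reacts by alpha-lithiation and a Fritsch–Buttenberg–Wiechell-type shift, and excess amide holds the product as acetylide 12 until the quench. The hindered amide should not add to the aryl ester at −78 °C, and the basic work-up spares the acid-labile alkynyl ether.

Step 9
Reactants: 14 diallyl malonate; 15 2,2,6-trimethyl-4H-1,3-dioxin-4-one
Product: 18 allyl 4-hydroxy-6-methyl-2-oxo-2H-pyran-3-carboxylate, via acetylketene 16 (not isolated), via acylmalonate 17 (not isolated)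
Conditions: NaH, THF, 0 °C; 15, toluene, 110 °C; 1 M HCl; toluene, reflux
Reagents that add atoms: none
Why: Thermal retro-hetero-Diels–Alder reaction of 15 releases acetylketene 16, which C-acylates the sodium enolate of 14 to give tricarbonyl 17. After acidification the enol oxygen of the methyl ketone closes onto one allyl ester (6-exo-trig lactonisation with loss of allyl alcohol), the known route from malonates to 3-alkoxycarbonyl-4-hydroxy-6-methyl-2-pyrones. The diallyl ester makes any alkoxide exchange degenerate.

Step 10
Reactants: 18 allyl 4-hydroxy-6-methyl-2-oxo-2H-pyran-3-carboxylate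
Product: 19 allyl 4-(methoxymethoxy)-6-methyl-2-oxo-2H-pyran-3-carboxylate
Conditions: MOMCl, iPr2NEt, CH2Cl2, 0 °C to rt
Reagents that add atoms: chloromethyl methyl ether (MOMCl), COCCl
Why: O-alkylation of the vinylogous acid at the C4 oxygen with the hard chloromethyl ether gives the 4-alkoxy-2-pyrone and keeps the conjugated lactone; the acetal removes the acidic proton that would otherwise add to the alkynyl ether in step 11.

Step 11
Reactants: 13 methyl 4-chloro-2-(ethynyloxy)-3-methoxy-5-(methoxymethoxy)benzoate; 19 allyl 4-(methoxymethoxy)-6-methyl-2-oxo-2H-pyran-3-carboxylate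
Product: 21 allyl 2-[3-chloro-2-methoxy-6-(methoxycarbonyl)-4-(methoxymethoxy)phenoxy]-6-(methoxymethoxy)-4-methylbenzoate, via bicyclic lactone 20 (not isolated)
Conditions: 19 (3 equiv), toluene (0.5 M), 110–130 °C, sealed tube, argon
Reagents that add atoms: none
Why: This is an inverse-electron-demand Diels–Alder reaction of a 2-pyrone-3-carboxylate with an ynol ether followed by loss of CO2, a known route to 2-alkoxybenzoates. The pyrone, made electron-poor by the lactone and the C3 ester, is the diene; the nucleophilic terminal carbon of 13 bonds first to pyrone C6, and the aryloxy-bearing carbon, which carries the developing positive charge, then closes onto C3 in an asynchronous [4+2] cycloaddition. This gives the 2-oxabicyclo[2.2.2]octadienone 20, which extrudes its lactone bridge as CO2 by retro-[4+2] reaction at the reaction temperature, driven by aromatisation. Ring B is therefore closed by intermolecular [4+2] cycloaddition (ring B bonds C1–C2 and C5–C6) and not by cyclisation of a chain. The two bridgehead stereocentres of 20 are tied to each other by the bicycle and vanish on aromatisation, so 21 has no stereocentre. The selectivity needed is regiochemical, ether oxygen next to the ester-bearing carbon, and the match between the nucleophilic alkyne terminus and the electrophilic C6 secures it. The allyl ester alkene is not electron-rich and does not compete, and the aryl alkynyl ether has no beta-hydrogen on its oxygen substituent and cannot fragment to a ketene on heating. The C4 acetal oxygen and the C6 methyl slow the reaction, which is why excess 19, high concentration and 110–130 °C are planned.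

Step 12
Reactants: 21 allyl 2-[3-chloro-2-methoxy-6-(methoxycarbonyl)-4-(methoxymethoxy)phenoxy]-6-(methoxymethoxy)-4-methylbenzoate
Product: 22 allyl 2-[3-chloro-4-hydroxy-2-methoxy-6-(methoxycarbonyl)phenoxy]-6-hydroxy-4-methylbenzoate
Conditions: 3 M HCl in MeOH, rt
Reagents that add atoms: none
Why: Acid-catalysed transacetalisation of both aryl MOM ethers to methanol; the methyl ester is unchanged in methanol, the di-ortho-substituted allyl ester is too hindered to transesterify, and the ring B carboxyl is still masked, so it cannot decarboxylate.

Step 13
Reactants: 22 allyl 2-[3-chloro-4-hydroxy-2-methoxy-6-(methoxycarbonyl)phenoxy]-6-hydroxy-4-methylbenzoate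
Product: 23 2-[3-chloro-4-hydroxy-2-methoxy-6-(methoxycarbonyl)phenoxy]-6-hydroxy-4-methylbenzoic acid
Conditions: Pd(PPh3)4 (cat.), morpholine, THF, rt; dilute aq. HCl work-up at 0 °C
Reagents that add atoms: none
Why: Tsuji–Trost deallylation: zerovalent palladium ionises the allyl ester to a pi-allyl complex and the carboxylate, and morpholine takes up the allyl group; neutral conditions at room temperature spare the methyl ester, the aryl chloride and the decarboxylation-prone acid.

## Compound list

1 | 3-chloro-2-methoxyphenol | COc1c(O)cccc1Cl | starting material
2 | 3-chloro-6-(hydroxymethyl)-2-methoxyphenol | COc1c(O)c(CO)ccc1Cl | intermediate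
3 | 4-chloro-2-hydroxy-3-methoxybenzaldehyde | COc1c(O)c(C=O)ccc1Cl | intermediate
4 | 4-chloro-2-hydroxy-3-methoxybenzoic acid | COc1c(O)c(C(=O)O)ccc1Cl | intermediate
5 | 4-chloro-2-hydroxy-3-methoxy-5-(sulfooxy)benzoic acid (present as its salt) | COc1c(O)c(C(=O)O)cc(OS(=O)(=O)O)c1Cl | intermediate
6 | 4-chloro-2,5-dihydroxy-3-methoxybenzoic acid | COc1c(O)c(C(=O)O)cc(O)c1Cl | intermediate
7 | methyl 4-chloro-2,5-dihydroxy-3-methoxybenzoate | COC(=O)c1cc(O)c(Cl)c(OC)c1O | intermediate
8 | methyl 4-chloro-2-hydroxy-3-methoxy-5-(methoxymethoxy)benzoate | COC(=O)c1cc(OCOC)c(Cl)c(OC)c1O | intermediate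
9 | methyl 4-chloro-2-(ethenyloxy)-3-methoxy-5-(methoxymethoxy)benzoate | COC(=O)c1cc(OCOC)c(Cl)c(OC)c1OC=C | intermediate
10 | methyl 4-chloro-2-(1,2-dibromoethoxy)-3-methoxy-5-(methoxymethoxy)benzoate (racemic) | COC(=O)c1cc(OCOC)c(Cl)c(OC)c1OC(Br)CBr | intermediate
11 | methyl 2-[(2-bromoethenyl)oxy]-4-chloro-3-methoxy-5-(methoxymethoxy)benzoate (mixture of E and Z isomers) | COC(=O)c1cc(OCOC)c(Cl)c(OC)c1OC=CBr | intermediate
12 | methyl 4-chloro-2-[(lithioethynyl)oxy]-3-methoxy-5-(methoxymethoxy)benzoate | COC(=O)c1cc(OCOC)c(Cl)c(OC)c1OC#C[Li] | intermediate
13 | methyl 4-chloro-2-(ethynyloxy)-3-methoxy-5-(methoxymethoxy)benzoate | COC(=O)c1cc(OCOC)c(Cl)c(OC)c1OC#C | intermediate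
14 | diallyl malonate (di(prop-2-en-1-yl) propanedioate) | C=CCOC(=O)CC(=O)OCC=C | starting material
15 | 2,2,6-trimethyl-4H-1,3-dioxin-4-one | CC1=CC(=O)OC(C)(C)O1 | starting material
16 | acetylketene (but-1-ene-1,3-dione) | CC(=O)C=C=O | intermediate
17 | diallyl 2-(3-oxobutanoyl)propanedioate | CC(=O)CC(=O)C(C(=O)OCC=C)C(=O)OCC=C | intermediate
18 | allyl 4-hydroxy-6-methyl-2-oxo-2H-pyran-3-carboxylate | CC1=CC(O)=C(C(=O)OCC=C)C(=O)O1 | intermediate
19 | allyl 4-(methoxymethoxy)-6-methyl-2-oxo-2H-pyran-3-carboxylate | CC1=CC(OCOC)=C(C(=O)OCC=C)C(=O)O1 | intermediate
20 | allyl 5-[3-chloro-2-methoxy-6-(methoxycarbonyl)-4-(methoxymethoxy)phenoxy]-8-(methoxymethoxy)-1-methyl-3-oxo-2-oxabicyclo[2.2.2]octa-5,7-diene-4-carboxylate (racemic, one enantiomer drawn; the two bridgeheads are tied by the bicycle) | C[C@]12OC(=O)[C@](C(=O)OCC=C)(C(OCOC)=C1)C(Oc3c(C(=O)OC)cc(OCOC)c(Cl)c3OC)=C2 | intermediate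
21 | allyl 2-[3-chloro-2-methoxy-6-(methoxycarbonyl)-4-(methoxymethoxy)phenoxy]-6-(methoxymethoxy)-4-methylbenzoate | COC(=O)c1cc(OCOC)c(Cl)c(OC)c1Oc1cc(C)cc(OCOC)c1C(=O)OCC=C | intermediate
22 | allyl 2-[3-chloro-4-hydroxy-2-methoxy-6-(methoxycarbonyl)phenoxy]-6-hydroxy-4-methylbenzoate | COC(=O)c1cc(O)c(Cl)c(OC)c1Oc1cc(C)cc(O)c1C(=O)OCC=C | intermediate
23 | 2-[3-chloro-4-hydroxy-2-methoxy-6-(methoxycarbonyl)phenoxy]-6-hydroxy-4-methylbenzoic acid | COC(=O)c1cc(O)c(Cl)c(OC)c1Oc1cc(C)cc(O)c1C(=O)O | target

## Step count and least certain steps

Total: 13 steps. Longest linear sequence: 11 steps (steps 1–8, then 11–13). The pyrone branch is 2 steps (9 and 10).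

**Step 11 (key step).** The cycloaddition may be too slow. The acetal oxygen at pyrone C4 feeds electron density into the diene, the C6 methyl hinders the first bond, and the ring A ester makes the aryloxy group a weaker donor. Thermal oligomerisation of 13, or its hydration by traces of water, could then outrun ring formation. The fallback gives up the cycloaddition and makes the ether bond by Ullmann coupling; it sets out from phenol 8 and rejoins the route at 21.
- Commercial 3-bromo-5-methylphenol F1 would be converted into 1-bromo-3-(methoxymethoxy)-5-methylbenzene F2 (MOMCl, iPr2NEt).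
- F2 would be lithiated between bromine and the acetal oxygen with LiN(iPr)2 at −78 °C and trapped with allyl chloroformate to give allyl 2-bromo-6-(methoxymethoxy)-4-methylbenzoate F3.
- Coupling of F3 with 8 (CuI, picolinic acid, K3PO4, DMSO, 90 °C) would give 21. The ortho ester of F3 helps the copper step, but the doubly hindered coupling is the reason this is only the reserve.

**Step 8.** The strong base may ortho-lithiate ring A at C6, which lies between the ester and the acetal oxygen. Acetylide 12 may add to the methyl ester of a second molecule, and the E isomer of 11 may eliminate incompletely. The fallback avoids strong base; it sets out from vinyl ether 9, bypasses 11 and rejoins at 13.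
- Addition of PhSeCl to 9 at −78 °C and loss of HCl with Et3N should give methyl 4-chloro-3-methoxy-5-(methoxymethoxy)-2-{[(E)-2-(phenylselanyl)ethenyl]oxy}benzoate F4.
- Oxidation with mCPBA at −78 °C would give the selenoxide, methyl 4-chloro-3-methoxy-5-(methoxymethoxy)-2-{[(E)-2-(phenylseleninyl)ethenyl]oxy}benzoate F5.
- Warming F5 with DABCO should give 13 by syn elimination, since the hydrogen on the oxygen-bearing carbon is cis to selenium in the E isomer.

**Step 6.** Transfer of the vinyl group to a phenol that is hindered on both sides, hydrogen-bonded and able to chelate copper may stall at low conversion. The fallback attaches the two carbons by alkylation; it sets out from 8 and rejoins at 9.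
- Alkylation of 8 with excess 1,2-dibromoethane (K2CO3, DMF, 60 °C) would give methyl 2-(2-bromoethoxy)-4-chloro-3-methoxy-5-(methoxymethoxy)benzoate F6.
- Displacement with PhSeNa (from PhSeSePh and NaBH4) would give methyl 4-chloro-3-methoxy-5-(methoxymethoxy)-2-[2-(phenylselanyl)ethoxy]benzoate F7.
- Oxidation with NaIO4 would give the selenoxide, methyl 4-chloro-3-methoxy-5-(methoxymethoxy)-2-[2-(phenylseleninyl)ethoxy]benzoate F8, which has hydrogen only on the oxygen-bearing carbon and should eliminate to 9 on warming with iPr2NH.

**Step 3.** Partial conversion is to be expected, and the hydroquinone may be oxidised further under alkaline persulfate. The fallback introduces the oxygen through a formyl group; it sets out from 4, replaces steps 3 and 4 and rejoins at 7.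
- Fischer esterification of 4 would give methyl 4-chloro-2-hydroxy-3-methoxybenzoate F9.
- Duff formylation (hexamethylenetetramine, CF3CO2H, 90 °C) at C5, the only free position para to the hydroxyl, would give methyl 4-chloro-5-formyl-2-hydroxy-3-methoxybenzoate F10.
- Dakin oxidation (H2O2, catalytic PhSeSePh, CH2Cl2) would give methyl 4-chloro-5-(formyloxy)-2-hydroxy-3-methoxybenzoate F11, and mild hydrolysis (aq. NaHCO3, THF) would give 7.

**Step 9.** Acetylketene 16 may dimerise or O-acylate the enolate instead of C-acylating it, and lactonisation of 17 may be incomplete. The fallback starts from a preformed pyrone; it does not use 14 and 15 and rejoins at 18.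
- Commercial 4-hydroxy-6-methyl-2H-pyran-2-one F12 would be O-acylated with allyl chloroformate and Et3N to give allyl 6-methyl-2-oxo-2H-pyran-4-yl carbonate F13.
- A DMAP-catalysed O-to-C alkoxycarbonyl shift (Steglich-type rearrangement) to the nucleophilic C3 would give 18.

## Further compounds

F1 | step 11 | 3-bromo-5-methylphenol | Cc1cc(O)cc(Br)c1
F2 | step 11 | 1-bromo-3-(methoxymethoxy)-5-methylbenzene | COCOc1cc(C)cc(Br)c1
F3 | step 11 | allyl 2-bromo-6-(methoxymethoxy)-4-methylbenzoate | C=CCOC(=O)c1c(Br)cc(C)cc1OCOC
F4 | step 8 | methyl 4-chloro-3-methoxy-5-(methoxymethoxy)-2-{[(E)-2-(phenylselanyl)ethenyl]oxy}benzoate | COC(=O)c1cc(OCOC)c(Cl)c(OC)c1O/C=C/[Se]c1ccccc1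
F5 | step 8 | methyl 4-chloro-3-methoxy-5-(methoxymethoxy)-2-{[(E)-2-(phenylseleninyl)ethenyl]oxy}benzoate | COC(=O)c1cc(OCOC)c(Cl)c(OC)c1O/C=C/[Se](=O)c1ccccc1
F6 | step 6 | methyl 2-(2-bromoethoxy)-4-chloro-3-methoxy-5-(methoxymethoxy)benzoate | COC(=O)c1cc(OCOC)c(Cl)c(OC)c1OCCBr
F7 | step 6 | methyl 4-chloro-3-methoxy-5-(methoxymethoxy)-2-[2-(phenylselanyl)ethoxy]benzoate | COC(=O)c1cc(OCOC)c(Cl)c(OC)c1OCC[Se]c1ccccc1
F8 | step 6 | methyl 4-chloro-3-methoxy-5-(methoxymethoxy)-2-[2-(phenylseleninyl)ethoxy]benzoate | COC(=O)c1cc(OCOC)c(Cl)c(OC)c1OCC[Se](=O)c1ccccc1
F9 | step 3 | methyl 4-chloro-2-hydroxy-3-methoxybenzoate | COC(=O)c1ccc(Cl)c(OC)c1O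
F10 | step 3 | methyl 4-chloro-5-formyl-2-hydroxy-3-methoxybenzoate | COC(=O)c1cc(C=O)c(Cl)c(OC)c1O
F11 | step 3 | methyl 4-chloro-5-(formyloxy)-2-hydroxy-3-methoxybenzoate | COC(=O)c1cc(OC=O)c(Cl)c(OC)c1O
F12 | step 9 | 4-hydroxy-6-methyl-2H-pyran-2-one | CC1=CC(O)=CC(=O)O1
F13 | step 9 | allyl 6-methyl-2-oxo-2H-pyran-4-yl carbonate | CC1=CC(OC(=O)OCC=C)=CC(=O)O1
A1 | alternative 1 | methyl trans-2-[2-(tert-butoxycarbonyl)-3-(methoxymethoxy)-5-methylphenoxy]-3,5-dioxocyclohexane-1-carboxylate (racemic, one enantiomer drawn) | COC(=O)[C@@H]1CC(=O)CC(=O)[C@H]1Oc1cc(C)cc(OCOC)c1C(=O)OC(C)(C)C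
A2 | alternative 1 | tert-butyl 2-(methoxymethoxy)-4-methyl-6-(2-oxopropoxy)benzoate | CC(=O)COc1cc(C)cc(OCOC)c1C(=O)OC(C)(C)C
A3 | alternative 1 | dimethyl fumarate | COC(=O)/C=C/C(=O)OC
A4 | alternative 2 | methyl 2-[2-({[tert-butyl(dimethyl)silyl]oxy}methyl)-3-hydroxy-5-methylphenoxy]-4-chloro-3-methoxy-5-(methoxymethoxy)benzoate | COC(=O)c1cc(OCOC)c(Cl)c(OC)c1Oc1cc(C)cc(O)c1CO[Si](C)(C)C(C)(C)C
A5 | alternative 2 | 3-methylcyclobut-2-en-1-one | CC1=CC(=O)C1
A6 | alternative 2 | methyl 2-[(3-{[tert-butyl(dimethyl)silyl]oxy}prop-1-yn-1-yl)oxy]-4-chloro-3-methoxy-5-(methoxymethoxy)benzoate | COC(=O)c1cc(OCOC)c(Cl)c(OC)c1OC#CCO[Si](C)(C)C(C)(C)C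
A7 | alternative 3 | 2-[3-chloro-6-(1,3-dioxolan-2-yl)-2-methoxy-4-(methoxymethoxy)phenoxy]-6-(methoxymethoxy)-4-methylbenzoic acid | COCOc1cc(C)cc(Oc2c(C3OCCO3)cc(OCOC)c(Cl)c2OC)c1C(=O)O
A8 | alternative 3 | 3-(methoxymethoxy)-5-methyl-2-(trimethylsilyl)phenyl trifluoromethanesulfonate | COCOc1cc(C)cc(OS(=O)(=O)C(F)(F)F)c1[Si](C)(C)C
A9 | alternative 3 | 3-chloro-6-(1,3-dioxolan-2-yl)-2-methoxy-4-(methoxymethoxy)phenol | COCOc1cc(C2OCCO2)c(O)c(OC)c1Cl
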